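Ring numbering used throughout: C1 (quaternary; Me and 4-methylpent-3-enyl), cis C2=C3, C4 (ester carbinol), C5 (Me, OH), cis C6=C7, C8 (ketone), C9 (bearing CH2OH)=C10, C11H2.
Retrosynthetic cuts: the C4 ester C–O bond, then the ring bond C8–C9, then C4–C5, C3–C4, C9–C10 and C1–C2, back to geraniol, trimethylsilylacetylene, a formyl ylide, α-angelica lactone and senecioic acid.
Enabling feature: C5(Me)(OH)–C6=C7–C8(=O) is the opened form of a 5,5-disubstituted furan-2(5H)-one (ring O–C5–C6=C7–C8), so a butenolide can offer C8 as acyl donor to a C9 vinyllithium and give back the C5 hydroxyl on opening.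
Forward order: the chain is joined linearly (C1 centre, C11–C9 arm with a (Z)-vinyl iodide, C2–C4 ynal, butenolide by aldol); the only ring, the 11-membered carbocycle, closes last at C8–C9 as the butenolide ring is spent.
Stereochemistry: C1 from a ligand-controlled copper-catalysed SN2′ alkynylation; C4 and C5 together from a catalyst-controlled vinylogous Mukaiyama aldol; cis alkenes from Lindlar reduction (C2=C3), the butenolide ring (C6=C7) and the (Z)-α-iodoenal (C9=C10).

Key step: step 15

Assumption: the target is taken as the open cis-4-hydroxy dienone drawn (not its transannular C5–O–C8 hemiketal), and the sense of induction in steps 2 and 12 is fixed by choosing the ligand antipode.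

Step 1
Reactants: 1 geraniol
Product: 2 geranyl diethyl phosphate
Conditions: ClP(O)(OEt)2, Et3N, DMAP (cat.), CH2Cl2, 0 °C → rt
Reagents that add atoms: diethyl chlorophosphate, CCOP(=O)(Cl)OCC
Why: Phosphorylation of a primary allylic alcohol with a chlorophosphate and an amine base is routine and leaves the (E)-alkene untouched.

Step 2
Reactants: 2 geranyl diethyl phosphate; 3 (trimethylsilyl)acetylene
Product: 5 trimethyl[(3S)-3-ethenyl-3,7-dimethyloct-6-en-1-yn-1-yl]silane, via alkynyl(diisobutyl)aluminium 4 (not isolated)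
Conditions: 3, i-Bu2AlH, Et3N (5 mol %), hexanes, 22 °C; then 2, CuCl2·2H2O (cat.), chiral 4,5-diphenylimidazolinium N-(2-sulfonatoaryl) salt/Ag2O (cat.), THF, −30 °C
Reagents that add atoms: none
Why: Copper-catalysed enantioselective allylic substitution (SN2′) of trisubstituted allylic phosphates with alkynyl(diisobutyl)aluminium reagents, which form by amine-catalysed deprotonative alumination of the terminal alkyne, is an established route to alkyne-bearing quaternary carbons, and the sulfonate-bridged carbene–copper complex (divalent copper salt reduced in the flask) delivers the alkynyl group to one face of C3 of the (E)-phosphate, the ligand antipode being chosen for the (S) centre.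

Step 3
Reactants: 5 the (S)-enyne
Product: 7 (3S)-3-methyl-3-(4-methylpent-3-en-1-yl)-5-(trimethylsilyl)pent-4-yn-1-ol, via trialkylborane 6 (not isolated)
Conditions: 9-BBN, THF, 0 °C → rt; then NaBO3·4H2O, H2O, rt
Reagents that add atoms: sodium perborate, [Na+].[O-]OB=O
Why: Hydroboration–oxidation, in which 9-BBN adds to the monosubstituted vinyl group far faster than to the trisubstituted alkene or the silyl-capped alkyne and puts boron on the terminal carbon, while the mild perborate oxidation spares the alkynyl C–Si bond.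

Step 4
Reactants: 7 the primary alcohol
Product: 8 (3S)-3-methyl-3-(4-methylpent-3-en-1-yl)-5-(trimethylsilyl)pent-4-ynal
Conditions: Dess–Martin periodinane, CH2Cl2, rt
Reagents that add atoms: none
Why: Dess–Martin oxidation of a primary alcohol stops at the aldehyde, and the neighbouring quaternary carbon rules out epimerisation.

Step 5
Reactants: 8 the aldehyde; 9 (formylmethylene)triphenylphosphorane
Product: 10 (2E,5S)-5-methyl-5-(4-methylpent-3-en-1-yl)-7-(trimethylsilyl)hept-2-en-6-ynal
Conditions: 9 (1.3 equiv), toluene, 80 °C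
Reagents that add atoms: none
Why: Wittig olefination with a stabilised formyl ylide gives the (E)-enal, and a small excess of ylide at moderate temperature limits a second homologation.

Step 6
Reactants: 10 the (E)-enal
Product: 11 (2Z,5S)-2-iodo-5-methyl-5-(4-methylpent-3-en-1-yl)-7-(trimethylsilyl)hept-2-en-6-ynal
Conditions: I2, K2CO3, DMAP (cat.), THF/H2O (1:1), rt
Reagents that add atoms: iodine, II
Why: Amine-catalysed α-iodination of an enal (conjugate addition of DMAP, iodination of the enolate, elimination) gives the thermodynamically preferred (Z)-2-iodoenal, in which iodine is cis to the C11 chain.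

Step 7
Reactants: 11 the (Z)-2-iodoenal
Product: 12 (2Z,5S)-2-iodo-5-methyl-5-(4-methylpent-3-en-1-yl)-7-(trimethylsilyl)hept-2-en-6-yn-1-ol
Conditions: NaBH4, CeCl3·7H2O, MeOH, −20 °C
Reagents that add atoms: none
Why: Luche reduction gives clean 1,2-reduction of the α-iodoenal without touching the C–I bond, the alkenes or the alkyne.

Step 8
Reactants: 12 the (Z)-2-iodoallyl alcohol
Product: 13 tert-butyl{[(2Z,5S)-2-iodo-5-methyl-5-(4-methylpent-3-en-1-yl)-7-(trimethylsilyl)hept-2-en-6-yn-1-yl]oxy}diphenylsilane
Conditions: t-BuPh2SiCl, imidazole, CH2Cl2, rt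
Reagents that add atoms: tert-butyl(chloro)diphenylsilane, CC(C)(C)[Si](Cl)(c1ccccc1)c1ccccc1
Why: Silylation of a primary allylic alcohol, with the TBDPS ether chosen because it survives the carbonate, Grignard, Lewis acid, organolithium and buffered fluoride conditions that follow.

Step 9
Reactants: 13 the bis-silyl compound
Product: 14 tert-butyl{[(2Z,5S)-5-ethynyl-2-iodo-5,9-dimethyldeca-2,8-dien-1-yl]oxy}diphenylsilane
Conditions: K2CO3 (cat.), MeOH/THF, rt
Reagents that add atoms: none
Why: Carbonate-catalysed methanolysis cleaves only the alkynyl C–Si bond, the silyl ether and the vinyl iodide being inert.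

Step 10
Reactants: 14 the terminal alkyne
Product: 17 (4S,6Z)-8-[(tert-butyldiphenylsilyl)oxy]-7-iodo-4-methyl-4-(4-methylpent-3-en-1-yl)oct-6-en-2-ynal, via bromomagnesium acetylide 15 (not isolated), via hemiaminal alkoxide 16 (not isolated)
Conditions: EtMgBr, THF, 0 → 40 °C; DMF, 0 °C → rt; inverse quench into aq. KH2PO4
Reagents that add atoms: N,N-dimethylformamide, CN(C)C=O
Why: Formylation of a magnesium acetylide with DMF supplies C4, the Grignard base deprotonating the alkyne without halogen–metal exchange at the vinyl iodide (which an alkyllithium would attack) and the buffered inverse quench releasing the ynal without conjugate addition of dimethylamine.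

Step 11
Reactants: 18 α-angelica lactone
Product: 19 5-methyl-2-(trimethylsilyloxy)furan
Conditions: Me3SiCl, Et3N, Et2O, 0 °C → rt; distillation
Reagents that add atoms: chlorotrimethylsilane, C[Si](C)(C)Cl
Why: Silyl dienol ether formation, in which soft enolisation of the β,γ-unsaturated lactone and O-silylation give the aromatic 2-silyloxyfuran.

Step 12
Reactants: 17 the ynal; 19 the silyloxyfuran
Product: 21 (5R)-5-[(1S,4S,6Z)-8-[(tert-butyldiphenylsilyl)oxy]-1-hydroxy-7-iodo-4-methyl-4-(4-methylpent-3-en-1-yl)oct-6-en-2-yn-1-yl]-5-methylfuran-2(5H)-one, via aldol trimethylsilyl ether 20 (not isolated)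
Conditions: Ti(OiPr)4 (20 mol %), BINOL (20 mol %, the antipode that gives Re-face attack), Et2O, −20 °C; then 1 M HCl, THF, 0 °C
Reagents that add atoms: none
Why: Catalytic asymmetric vinylogous Mukaiyama aldol of a 2-silyloxyfuran with an aldehyde under a BINOL–titanium Lewis acid, in which the furan reacts at its methyl-bearing carbon, attack on the Re face of the slim ynal carbonyl sets C4 (S), and an open transition state with the furan oxygen turned away from the carbonyl oxygen should set C5 (R), so that the two oxygens are anti in the C3–C6 zigzag.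

Step 13
Reactants: 21 the butenolide propargylic alcohol
Product: 22 (5R)-5-[(1S,2Z,4S,6Z)-8-[(tert-butyldiphenylsilyl)oxy]-1-hydroxy-7-iodo-4-methyl-4-(4-methylpent-3-en-1-yl)octa-2,6-dien-1-yl]-5-methylfuran-2(5H)-one
Conditions: H2 (1 atm), Pd/CaCO3 poisoned with Pb(OAc)2 (Lindlar catalyst), quinoline, EtOAc, 0 °C, stopped at one equivalent of H2
Reagents that add atoms: none
Why: Lindlar semi-hydrogenation adds hydrogen syn to the alkyne to give the cis C2=C3 alkene, and the lead- and quinoline-poisoned surface should spare the hindered trisubstituted vinyl iodide, the butenolide alkene and the trisubstituted alkene while the more strongly bound alkyne is present.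

Step 14
Reactants: 22 the cis-allylic alcohol
Product: 23 (5R)-5-[(1S,2Z,4S,6Z)-8-[(tert-butyldiphenylsilyl)oxy]-7-iodo-4-methyl-4-(4-methylpent-3-en-1-yl)-1-[(triethylsilyl)oxy]octa-2,6-dien-1-yl]-5-methylfuran-2(5H)-one
Conditions: Et3SiOTf, 2,6-lutidine, CH2Cl2, −78 °C
Reagents that add atoms: triethylsilyl trifluoromethanesulfonate, CC[Si](CC)(CC)OS(=O)(=O)C(F)(F)F
Why: Silyl triflate silylation of the hindered secondary alcohol gives a triethylsilyl ether that blocks retro-aldol and translactonisation, is inert to t-BuLi at low temperature and can later be removed beside the TBDPS ether, while the butenolide cannot be enolised because C5 bears no hydrogen.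

Step 15
Reactants: 23 the vinyl iodide tethered to the butenolide
Product: 26 (1S,2Z,4S,5R,6Z,9Z)-9-{[(tert-butyldiphenylsilyl)oxy]methyl}-5-hydroxy-1,5-dimethyl-1-(4-methylpent-3-en-1-yl)-4-[(triethylsilyl)oxy]cycloundeca-2,6,9-trien-8-one (overview numbering), via vinyllithium 24 (not isolated), via bridged lactol alkoxide 25 (not isolated)
Conditions: t-BuLi (2.0 equiv), THF/Et2O/pentane (4:1:1), 0.002 M, −100 °C; then AcOH, −100 °C → rt
Reagents that add atoms: none
Why: Proposed new method: t-BuLi exchanges the C9 iodide within seconds at −100 °C (the second equivalent destroys t-BuI), and the configurationally stable vinyllithium 24 adds 1,2 to the lactone carbonyl C8 in an 11-exo-trig closure of the carbocycle, giving the oxygen-bridged lactol alkoxide 25, whose C8–O ring bond opens on protonation and warming to free the C5 tertiary alcohol and the cross-conjugated dienone. The closest known reactions are the Parham cyclization and related halogen–lithium exchange-initiated cycloacylations of esters and lactones, known for small rings, and the intermolecular addition of alkenyllithiums to 5,5-disubstituted butenolides, which stops at the lactol or cis-4-hydroxy enone; an 11-membered ring has not been closed in this way. No stereocentre is created in 26: C1, C4 and C5 are untouched, the transient C8 centre of 25 is fixed by the bridge and lost on opening, the C9=C10 geometry is carried over with retention from the (Z)-iodide, and C6=C7 stays cis because it was a ring alkene. The step needs exchange before any attack of t-BuLi on the lactone, 1,2- over 1,4-addition and ring closure over oligomerisation; these rest on the very fast iodine–lithium exchange, on a hard sp2 organolithium meeting a lactone that cannot be deprotonated at the fully substituted C5, and on high dilution. The tether is pre-bent by the cis C2=C3 alkene, the quaternary C1 and the substituted C4/C5 pair, and the tetrahedral alkoxide 25 hides the ketone until the acetic acid quench, so no second addition can follow.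

Step 16
Reactants: 26 the bis-silylated hydroxy dienone
Product: 27 (1S,2Z,4S,5R,6Z,9Z)-9-{[(tert-butyldiphenylsilyl)oxy]methyl}-4,5-dihydroxy-1,5-dimethyl-1-(4-methylpent-3-en-1-yl)cycloundeca-2,6,9-trien-8-one (overview numbering)
Conditions: HF·pyridine, pyridine, THF, 0 °C
Reagents that add atoms: none
Why: Buffered HF·pyridine at 0 °C cleaves the triethylsilyl ether far faster than the primary TBDPS ether, and the alcohol-free medium avoids trapping the transannular hemiketal as a mixed ketal.

Step 17
Reactants: 27 the C4,C5-diol; 28 3-methylbut-2-enoic acid (senecioic acid)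
Product: 30 (1S,2Z,4S,5R,6Z,9Z)-9-{[(tert-butyldiphenylsilyl)oxy]methyl}-5-hydroxy-1,5-dimethyl-1-(4-methylpent-3-en-1-yl)-8-oxocycloundeca-2,6,9-trien-4-yl 3-methylbut-2-enoate (overview numbering), via O-acylisourea 29 (not isolated)
Conditions: 28, DCC, DMAP, CH2Cl2, 0 °C → rt
Reagents that add atoms: none
Why: Steglich esterification transfers the DMAP-activated acyl group to the secondary C4 alcohol, the tertiary C5 alcohol being too hindered to react and the primary alcohol still silylated.

Step 18
Reactants: 30 the silylated ester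
Product: 31 CNP0230506.3, (1S,2Z,4S,5R,6Z,9Z)-5-hydroxy-9-(hydroxymethyl)-1,5-dimethyl-1-(4-methylpent-3-en-1-yl)-8-oxocycloundeca-2,6,9-trien-4-yl 3-methylbut-2-enoate (overview numbering)
Conditions: HF·pyridine, THF, 0 °C → rt
Reagents that add atoms: none
Why: Fluoride cleavage of the primary TBDPS ether under mildly acidic conditions should leave the senecioate, the tertiary alcohol and the dienone intact.

Compound list
1 | geraniol, (2E)-3,7-dimethylocta-2,6-dien-1-ol | CC(C)=CCC/C(C)=C/CO | starting material
2 | geranyl diethyl phosphate | CC(C)=CCC/C(C)=C/COP(=O)(OCC)OCC | intermediate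
3 | (trimethylsilyl)acetylene | C#C[Si](C)(C)C | starting material
4 | diisobutyl[(trimethylsilyl)ethynyl]aluminium (formed in the flask, not isolated) | CC(C)C[Al](CC(C)C)C#C[Si](C)(C)C | intermediate
5 | trimethyl[(3S)-3-ethenyl-3,7-dimethyloct-6-en-1-yn-1-yl]silane | CC(C)=CCC[C@](C=C)(C)C#C[Si](C)(C)C | intermediate
6 | B-alkyl-9-BBN from anti-Markovnikov addition to the vinyl group of 5, quaternary centre unchanged (not isolated) | CC(C)=CCC[C@](CCB1C2CCCC1CCC2)(C)C#C[Si](C)(C)C | intermediate
7 | (3S)-3-methyl-3-(4-methylpent-3-en-1-yl)-5-(trimethylsilyl)pent-4-yn-1-ol | CC(C)=CCC[C@](CCO)(C)C#C[Si](C)(C)C | intermediate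
8 | (3S)-3-methyl-3-(4-methylpent-3-en-1-yl)-5-(trimethylsilyl)pent-4-ynal | CC(C)=CCC[C@](CC=O)(C)C#C[Si](C)(C)C | intermediate
9 | (formylmethylene)triphenylphosphorane | O=CC=P(c1ccccc1)(c1ccccc1)c1ccccc1 | starting material
10 | (2E,5S)-5-methyl-5-(4-methylpent-3-en-1-yl)-7-(trimethylsilyl)hept-2-en-6-ynal | CC(C)=CCC[C@](C/C=C/C=O)(C)C#C[Si](C)(C)C | intermediate
11 | (2Z,5S)-2-iodo-5-methyl-5-(4-methylpent-3-en-1-yl)-7-(trimethylsilyl)hept-2-en-6-ynal | CC(C)=CCC[C@](C/C=C(\I)C=O)(C)C#C[Si](C)(C)C | intermediate
12 | (2Z,5S)-2-iodo-5-methyl-5-(4-methylpent-3-en-1-yl)-7-(trimethylsilyl)hept-2-en-6-yn-1-ol | CC(C)=CCC[C@](C/C=C(\I)CO)(C)C#C[Si](C)(C)C | intermediate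
13 | TBDPS ether of 12 | CC(C)=CCC[C@](C/C=C(\I)CO[Si](c1ccccc1)(c1ccccc1)C(C)(C)C)(C)C#C[Si](C)(C)C | intermediate
14 | tert-butyl{[(2Z,5S)-5-ethynyl-2-iodo-5,9-dimethyldeca-2,8-dien-1-yl]oxy}diphenylsilane | CC(C)=CCC[C@](C/C=C(\I)CO[Si](c1ccccc1)(c1ccccc1)C(C)(C)C)(C)C#C | intermediate
15 | bromomagnesium acetylide of 14 (not isolated) | CC(C)=CCC[C@](C/C=C(\I)CO[Si](c1ccccc1)(c1ccccc1)C(C)(C)C)(C)C#C[Mg]Br | intermediate
16 | bromomagnesium hemiaminal alkoxide from 15 and DMF (not isolated) | CC(C)=CCC[C@](C/C=C(\I)CO[Si](c1ccccc1)(c1ccccc1)C(C)(C)C)(C)C#CC(O[Mg]Br)N(C)C | intermediate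
17 | (4S,6Z)-8-[(tert-butyldiphenylsilyl)oxy]-7-iodo-4-methyl-4-(4-methylpent-3-en-1-yl)oct-6-en-2-ynal | CC(C)=CCC[C@](C/C=C(\I)CO[Si](c1ccccc1)(c1ccccc1)C(C)(C)C)(C)C#CC=O | intermediate
18 | α-angelica lactone, 5-methylfuran-2(3H)-one | CC1=CCC(=O)O1 | starting material
19 | 5-methyl-2-(trimethylsilyloxy)furan | Cc1ccc(O[Si](C)(C)C)o1 | intermediate
20 | trimethylsilyl ether of aldol 21 (not isolated) | CC(C)=CCC[C@](C/C=C(\I)CO[Si](c1ccccc1)(c1ccccc1)C(C)(C)C)(C)C#C[C@H](O[Si](C)(C)C)[C@]1(C)OC(=O)C=C1 | intermediate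
21 | (5R)-5-[(1S,4S,6Z)-8-(TBDPS-oxy)-1-hydroxy-7-iodo-4-methyl-4-(4-methylpent-3-en-1-yl)oct-6-en-2-yn-1-yl]-5-methylfuran-2(5H)-one | CC(C)=CCC[C@](C/C=C(\I)CO[Si](c1ccccc1)(c1ccccc1)C(C)(C)C)(C)C#C[C@H](O)[C@]1(C)OC(=O)C=C1 | intermediate
22 | (5R)-5-[(1S,2Z,4S,6Z)-8-(TBDPS-oxy)-1-hydroxy-7-iodo-4-methyl-4-(4-methylpent-3-en-1-yl)octa-2,6-dien-1-yl]-5-methylfuran-2(5H)-one | CC(C)=CCC[C@](C/C=C(\I)CO[Si](c1ccccc1)(c1ccccc1)C(C)(C)C)(C)/C=C\[C@H](O)[C@]1(C)OC(=O)C=C1 | intermediate
23 | triethylsilyl ether of 22 at C4 | CC(C)=CCC[C@](C/C=C(\I)CO[Si](c1ccccc1)(c1ccccc1)C(C)(C)C)(C)/C=C\[C@H](O[Si](CC)(CC)CC)[C@]1(C)OC(=O)C=C1 | intermediate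
24 | C9 vinyllithium from 23, lithium cis to C11 as iodine was (not isolated) | CC(C)=CCC[C@](C/C=C(\[Li])CO[Si](c1ccccc1)(c1ccccc1)C(C)(C)C)(C)/C=C\[C@H](O[Si](CC)(CC)CC)[C@]1(C)OC(=O)C=C1 | intermediate
25 | lithium alkoxide of the bridged lactol, a 12-oxabicyclo[7.2.1]dodecatriene with oxygen spanning C5 and C8 (not isolated) | CC(C)=CCC[C@]1(C)/C=C\[C@H](O[Si](CC)(CC)CC)[C@@]2(C)C=C[C@](O[Li])(O2)/C(CO[Si](c3ccccc3)(c3ccccc3)C(C)(C)C)=C\C1 | intermediate
26 | (1S,2Z,4S,5R,6Z,9Z)-9-[(TBDPS-oxy)methyl]-5-hydroxy-1,5-dimethyl-1-(4-methylpent-3-en-1-yl)-4-(triethylsilyloxy)cycloundeca-2,6,9-trien-8-one (overview numbering) | CC(C)=CCC[C@]1(C)/C=C\[C@H](O[Si](CC)(CC)CC)[C@](C)(O)/C=C\C(=O)/C(CO[Si](c2ccccc2)(c2ccccc2)C(C)(C)C)=C\C1 | intermediate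
27 | C4,C5-diol of 26 (triethylsilyl removed) | CC(C)=CCC[C@]1(C)/C=C\[C@H](O)[C@](C)(O)/C=C\C(=O)/C(CO[Si](c2ccccc2)(c2ccccc2)C(C)(C)C)=C\C1 | intermediate
28 | 3-methylbut-2-enoic acid (senecioic acid) | CC(C)=CC(=O)O | starting material
29 | O-(3-methylbut-2-enoyl)-N,N'-dicyclohexylisourea (not isolated) | CC(C)=CC(=O)OC(=NC1CCCCC1)NC1CCCCC1 | intermediate
30 | C4 senecioate of 27, TBDPS ether retained | CC(C)=CCC[C@]1(C)/C=C\[C@H](OC(=O)C=C(C)C)[C@](C)(O)/C=C\C(=O)/C(CO[Si](c2ccccc2)(c2ccccc2)C(C)(C)C)=C\C1 | intermediate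
31 | CNP0230506.3, (1S,2Z,4S,5R,6Z,9Z)-5-hydroxy-9-(hydroxymethyl)-1,5-dimethyl-1-(4-methylpent-3-en-1-yl)-8-oxocycloundeca-2,6,9-trien-4-yl 3-methylbut-2-enoate (overview numbering) | CC(C)=CCC[C@]1(C)/C=C\[C@H](OC(=O)C=C(C)C)[C@](C)(O)/C=C\C(=O)/C(CO)=C\C1 | target

Total step count: 18. Longest linear sequence: 17 steps (geraniol to the target, steps 1–10 and 12–18; step 11 is the side branch).

Steps most likely to fail

Step 15. The ring closure may lose to addition of t-BuLi to the lactone, or to intermolecular acylation that gives oligomers, if the 11-membered transition state is slower than expected. The fallback keeps the C8–C9 closure but uses known chemistry. From 23, DIBAL-H (1 equiv, CH2Cl2, −78 °C) should reduce the butenolide to the 5-substituted 5-methyl-2,5-dihydrofuran-2-ol (lactol) F1, which reacts through its open cis-4-hydroxy enal form. A Nozaki–Hiyama–Kishi macrocyclization (CrCl2, NiCl2 cat., DMSO, high dilution, rt) of the vinyl iodide onto that aldehyde should give the 11-membered C5,C8-diol F2 as a mixture of C8 epimers. MnO2 in CH2Cl2 then oxidises only the secondary bis-allylic alcohol, and the route is rejoined at 26.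

Step 12. Enantiofacial control at the aldehyde may be good while the relative topicity is the opposite of what is needed, or poor, so that the quaternary C5 is set wrongly. The fallback sets C5 by the aldol and C4 by a reduction. From 17 and 19 the aldol is run with the antipodal BINOL–Ti(OiPr)4 catalyst, so that the preferred syn pair has C5 correct; it gives, through its trimethylsilyl ether F3, the (4R,5R) alcohol F4. Dess–Martin oxidation gives the ynone F5. Corey–Bakshi–Shibata reduction ((R)-2-methyl-CBS-oxazaborolidine, catecholborane, toluene, −78 °C; the antipode if the alkynyl arm proves the larger group) should then deliver the (4S) alcohol and return to 21.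

Step 13. Hydrogenolysis of the C–I bond or reduction of the butenolide alkene may compete at the palladium surface, since the alkyne is hindered on both sides. The fallback replaces catalytic hydrogenation by an electron-transfer reduction. From 21, activated zinc (Zn dust treated with Cu(OAc)2 and AgNO3, MeOH/H2O, rt to 40 °C) reduces propargylic alcohols to cis-alkenes and offers no surface for oxidative addition into the vinyl C–I bond. It should lead directly to 22 and makes no new compound.

Further compounds
F1 | step 15 | lactol from 23, 5-substituted 5-methyl-2,5-dihydrofuran-2-ol (anomers) | CC(C)=CCC[C@](C/C=C(\I)CO[Si](c1ccccc1)(c1ccccc1)C(C)(C)C)(C)/C=C\[C@H](O[Si](CC)(CC)CC)[C@]1(C)OC(O)C=C1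
F2 | step 15 | 11-membered C5,C8-diol, C8 epimers (C8 carbinol in place of the ketone of 26) | CC(C)=CCC[C@]1(C)/C=C\[C@H](O[Si](CC)(CC)CC)[C@](C)(O)/C=C\C(O)/C(CO[Si](c2ccccc2)(c2ccccc2)C(C)(C)C)=C\C1
F3 | step 12 | trimethylsilyl ether of the (4R,5R) aldol (not isolated) | CC(C)=CCC[C@](C/C=C(\I)CO[Si](c1ccccc1)(c1ccccc1)C(C)(C)C)(C)C#C[C@@H](O[Si](C)(C)C)[C@]1(C)OC(=O)C=C1
F4 | step 12 | (4R,5R) alcohol, C4 epimer of 21 | CC(C)=CCC[C@](C/C=C(\I)CO[Si](c1ccccc1)(c1ccccc1)C(C)(C)C)(C)C#C[C@@H](O)[C@]1(C)OC(=O)C=C1
F5 | step 12 | ynone, C4 ketone of 21 | CC(C)=CCC[C@](C/C=C(\I)CO[Si](c1ccccc1)(c1ccccc1)C(C)(C)C)(C)C#CC(=O)[C@]1(C)OC(=O)C=C1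
F0 | step 13 | none | none
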